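Ask which recipe ends with more E: oak, with the whole J in from the start, or larch, with J fed in steadily.

| flask | J | Q | X | remark | time |
|---|---|---|---|---|---|
| teal | 0.20 M (fed, over 15 h) | 0.050 M | 3.2 mM | run made earlier |  |
| amber | 0.20 M (fed, over 15 h) | 0.20 M | 3.2 mM | run made earlier |  |
| oak | 0.20 M | 0.100 M | 3.2 mM | everything together at the start | 15 h |
| larch | 0.20 M (fed, over 15 h) | 0.100 M | 3.2 mM |  | 15 h |

| run | time / h | E / % | J / % |
|---|---|---|---|
| teal | 1.33 | 0.7 | 4.9 |
| teal | 4.00 | 3.0 | 8.7 |
| teal | 6.00 | 6.1 | 11.4 |
| teal | 10.0 | 11.5 | 16.5 |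
| teal | 15.0 | 17.9 | 22.7 |
| teal | 20.0 | 21.5 | 11.3 |
| amber | 1.33 | 0.7 | 4.7 |
| amber | 2.50 | 2.1 | 6.5 |
| amber | 4.00 | 3.6 | 8.9 |
| amber | 6.00 | 5.7 | 10.4 |
| amber | 10.0 | 10.0 | 15.7 |
| amber | 20.0 | 19.4 | 9.1 |

(each reading ± 0.3 percentage points)

- which of the two ends with the higher amount of E, in percent of the J charged ("neither" if they lie within 2 percentage points) (oak / larch / neither)
- E at the end, in percent of the J charged, oak
- E at the end, in percent of the J charged, larch

- percentages count the whole charge, also what has not yet gone in

Start from teal, which is larch's recipe with less Q, and treat Q as a small correction to it. Teal holds Q at a quarter of the J charge and amber holds it at the full J charge. At 20.0 h, amber's E reads 2.1 percentage points under teal's, so reckon: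

toll = (1 − 19.4% / 21.5%) / (1.00 − 0.250) = 0.130

Call this the Q toll: the share of E lost for each whole J charge of Q added. Larch holds Q at half of the J charge, so correct teal's reading at the end of the feed:

larch E = 17.9% × (1 − 0.130 × 0.250) = 17.3%

The toll rests on one difference of two readings, each with a scatter of 0.3 points, so test it on the pair at 10.0 h:

toll = 0.174, larch E = 17.1%

The toll moves larch by 0.2 points, but the weak link is teal's reading of 17.9%: nearly all of its scatter of 0.3 points passes into larch. So keep 17.3% as my figure, with that scatter on it. Neither earlier run was charged like oak, so the toll gives no figure for oak. It can carry an oak figure from one Q to another.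

The forecast says oak ends higher, with 23% for oak and 16.4% for larch, arguing that in oak “J meets fresh catalyst”. Its larch figure lies below mine.

The flask gives oak as the higher: 28.4% for oak and 17.1% for larch.

    J + X ⇌ E + X, rate k1*[J]*[X] forward; the back reaction follows from the equilibrium constant (K = 6.70, k = 0.0200 L mol⁻¹ s⁻¹)
    E + X ⇌ G + X, rate k2*[X]*[E] forward; the back reaction follows from the equilibrium constant (K = 0.740, k = 0.00100 L mol⁻¹ s⁻¹)
    G + X ⇌ J + X, rate k3*[X]*[G] forward; the back reaction follows from the equilibrium constant (k = 0.0180 L mol⁻¹ s⁻¹)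
    J ⇌ D (K = 0.760, k = 1.40 × 10⁻⁵ s⁻¹)
    J + Q → L (k = 9.60 × 10⁻⁵ L mol⁻¹ s⁻¹)
    2 X → Z (k = 0.00870 L mol⁻¹ s⁻¹)

In oak at 0.355 h, J went into E 6.3 times as fast as it went with Q into L (a selectivity factor, counting the forward rate of the step into E), and at the end L stood at 6.78% of the charge against 28.4% for E. Set the toll on oak's 28.4%, raise Q to 0.850 of the J charge, as in a neighbour flask otherwise like oak, and E comes to 27.1%; that neighbour ended at 27.5%.

All runs stem from a simulated flask for substances that don't exist; noise was put on by code.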